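**Retrosynthetic overview** (side chain numbered C1 = benzylic to C17)

1. C8=C9 (Z): final Wittig between the unprotected resorcinol phosphonium salt 15 (ring + C1–C8) and the hydroxy-enal 9 (C9–C17); no protecting group is removed after it.
2. C11=C12 (Z) and C9–C11: Wittig of lactol 5 (C12–C17) with the C3 acetal ylide from 6, then acetal hydrolysis to 9.
3. Key bond C14–C15: the Grignard reagent of bromoacetal 2, a propanal homoenolate (β-carbanion of a masked aldehyde), opens (S)-propylene oxide 1 at CH2. Both carbons are electrophilic in their native form. C16 (S) comes with the epoxide and is never protected.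
4. Aryl–C1: Kochi coupling of 3,5-dimethoxyphenylmagnesium bromide with 1,8-dibromooctane, demethylation before any alkene exists, then PPh3.
5. Rings: the arene is bought. The only ring formed is the lactol (oxane) of 5 in step 1, and it is opened again in step 2.

Assumption: lactol 5 is drawn in its ring form (both anomers); it reacts through the open (S)-5-hydroxyhexanal.

**Step 1**
Reactants: 1 (S)-2-methyloxirane [(S)-propylene oxide]; 2 2-(2-bromoethyl)-1,3-dioxolane
Product: 5 (6S)-6-methyloxan-2-ol [lactol of (S)-5-hydroxyhexanal; anomer mixture], via Grignard reagent 3 (not isolated), via hydroxy acetal 4 (not isolated)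
Conditions: 2 (1.3 equiv), Mg, THF, 25–30 °C; CuI (10 mol %), −30 °C, then 1, −30 → 0 °C; then 2 M aq. HCl into the same flask, rt, 4 h
Reagents that add atoms: water, O
Why: Cu(I)-catalysed SN2 epoxide opening by a homoenolate (d3, masked β-formylethyl) Grignard reagent occurs only at the unhindered CH2, so the C–O stereocentre of 1 becomes C16 (S) unchanged, and aqueous acid then hydrolyses the dioxolane, the freed aldehyde being trapped by the new hydroxyl as the six-membered lactol.

**Step 2**
Reactants: 5 (6S)-6-methyloxan-2-ol; 6 [2-(1,3-dioxolan-2-yl)ethyl]triphenylphosphonium bromide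
Product: 8 (2S,6Z)-8-(1,3-dioxolan-2-yl)oct-6-en-2-ol, via ylide 7 (not isolated)
Conditions: 6 (2.6 equiv), NaHMDS (2.5 equiv), THF, 0 °C; then 5, −78 °C → rt; aq. NH4Cl
Reagents that add atoms: none
Why: Wittig olefination of the lactol (through its open hydroxy-aldehyde form) with a non-stabilised ylide under lithium-free conditions gives the (Z)-alkene by kinetic cis-oxaphosphetane formation; excess ylide compensates for the free OH, and the acetal and C16 are untouched.

**Step 3**
Reactants: 8 (2S,6Z)-8-(1,3-dioxolan-2-yl)oct-6-en-2-ol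
Product: 9 (3Z,8S)-8-hydroxynon-3-enal
Conditions: SiO2 wetted with 15 % aq. H2SO4, CH2Cl2, rt; filtered through NaHCO3; crude used at once
Reagents that add atoms: water, O
Why: Heterogeneous acid-catalysed acetal hydrolysis on wet silica is mild enough to release the (Z)-β,γ-unsaturated aldehyde before the double bond migrates into conjugation; the secondary alcohol and its stereocentre are inert.

**Step 4**
Reactants: 10 1-bromo-3,5-dimethoxybenzene; 11 1,8-dibromooctane
Product: 13 1-(8-bromooctyl)-3,5-dimethoxybenzene, via aryl Grignard 12 (not isolated)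
Conditions: 10, Mg, THF, reflux; added to 11 (3 equiv), Li2CuCl4 (3 mol %), THF, 0 °C → rt
Reagents that add atoms: none
Why: Kochi copper-catalysed cross-coupling of an aryl Grignard reagent with a primary alkyl bromide; the threefold excess of dibromide (recovered by distillation) keeps it to mono-substitution.

**Step 5**
Reactants: 13 1-(8-bromooctyl)-3,5-dimethoxybenzene
Product: 14 5-(8-bromooctyl)benzene-1,3-diol
Conditions: BBr3 (3 equiv), CH2Cl2, −78 °C → rt; then H2O
Reagents that add atoms: none
Why: BBr3 ether cleavage (Lewis acid–base complex, then SN2 demethylation by bromide) is done here, where there is no alkene or carbinol to damage; the primary alkyl bromide is inert.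

**Step 6**
Reactants: 14 5-(8-bromooctyl)benzene-1,3-diol
Product: 15 [8-(3,5-dihydroxyphenyl)octyl]triphenylphosphonium bromide
Conditions: PPh3 (1.5 equiv), MeCN, reflux, 48 h; precipitated with Et2O
Reagents that add atoms: triphenylphosphine, c1ccc(cc1)P(c1ccccc1)c1ccccc1
Why: SN2 quaternisation of triphenylphosphine by the primary bromide under neutral conditions, where the free phenols cannot O-alkylate.

**Step 7**
Reactants: 15 [8-(3,5-dihydroxyphenyl)octyl]triphenylphosphonium bromide; 9 (3Z,8S)-8-hydroxynon-3-enal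
Product: 17 5-[(8Z,11Z,16S)-16-hydroxyheptadeca-8,11-dien-1-yl]benzene-1,3-diol (hansfordiol D), via phenoxide ylide 16 (not isolated)
Conditions: 15 (1.3 equiv), NaHMDS (3.8 equiv), THF/DMPU 5:1, 0 °C; then 9 (1.0 equiv), −78 °C → rt; aq. NH4Cl
Reagents that add atoms: none
Why: Z-selective Wittig olefination in which two equivalents of base hold the phenols as sodium phenoxides and the third forms the non-stabilised ylide, which at −78 °C adds to the aldehyde faster than it enolises it and gives the second (Z)-alkene under kinetic control; the C11=C12 geometry and C16 are not touched.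

**Compound list**

1 | (S)-2-methyloxirane | C[C@H]1CO1 | starting material
2 | 2-(2-bromoethyl)-1,3-dioxolane | BrCCC1OCCO1 | starting material
3 | [2-(1,3-dioxolan-2-yl)ethyl]magnesium bromide (formed in the flask) | Br[Mg]CCC1OCCO1 | intermediate
4 | (2S)-5-(1,3-dioxolan-2-yl)pentan-2-ol (formed in the flask) | C[C@H](O)CCCC1OCCO1 | intermediate
5 | (6S)-6-methyloxan-2-ol | C[C@H]1CCCC(O)O1 | intermediate
6 | [2-(1,3-dioxolan-2-yl)ethyl]triphenylphosphonium bromide | [Br-].C1COC(CC[P+](c2ccccc2)(c2ccccc2)c2ccccc2)O1 | starting material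
7 | [2-(1,3-dioxolan-2-yl)ethylidene]triphenylphosphorane (formed in the flask) | C1COC(CC=P(c2ccccc2)(c2ccccc2)c2ccccc2)O1 | intermediate
8 | (2S,6Z)-8-(1,3-dioxolan-2-yl)oct-6-en-2-ol | C[C@H](O)CCC/C=C\CC1OCCO1 | intermediate
9 | (3Z,8S)-8-hydroxynon-3-enal | C[C@H](O)CCC/C=C\CC=O | intermediate
10 | 1-bromo-3,5-dimethoxybenzene | COc1cc(Br)cc(OC)c1 | starting material
11 | 1,8-dibromooctane | BrCCCCCCCCBr | starting material
12 | (3,5-dimethoxyphenyl)magnesium bromide (formed in the flask) | COc1cc([Mg]Br)cc(OC)c1 | intermediate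
13 | 1-(8-bromooctyl)-3,5-dimethoxybenzene | COc1cc(CCCCCCCCBr)cc(OC)c1 | intermediate
14 | 5-(8-bromooctyl)benzene-1,3-diol | Oc1cc(CCCCCCCCBr)cc(O)c1 | intermediate
15 | [8-(3,5-dihydroxyphenyl)octyl]triphenylphosphonium bromide | [Br-].Oc1cc(CCCCCCCC[P+](c2ccccc2)(c2ccccc2)c2ccccc2)cc(O)c1 | intermediate
16 | disodium 5-[8-(triphenyl-λ5-phosphanylidene)octyl]benzene-1,3-diolate (formed in the flask) | [Na+].[Na+].[O-]c1cc(CCCCCCCC=P(c2ccccc2)(c2ccccc2)c2ccccc2)cc([O-])c1 | intermediate
17 | 5-[(8Z,11Z,16S)-16-hydroxyheptadeca-8,11-dien-1-yl]benzene-1,3-diol (hansfordiol D) | C[C@H](O)CCC/C=C\C/C=C\CCCCCCCc1cc(O)cc(O)c1 | target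

**Step count:** 7 steps in total. Longest linear sequence: 4 steps (1 → 2 → 3 → 7, or 4 → 5 → 6 → 7).

**Steps most likely to fail, with fallbacks**

Step 1 (heat-sensitive acetal Grignard; hydrolysis and isolation of a small, water-soluble lactol in one flask). The fallback sets out from 1 and comes back at 5. It keeps the same C14–C15 bond but uses a terminal alkene instead of the dioxolane as the latent aldehyde of the nucleophile. Commercial but-3-enylmagnesium bromide with CuI (10 mol %) in THF at −30 °C opens 1 to give (2S)-hept-6-en-2-ol F1. Ozonolysis (O3, CH2Cl2/MeOH, −78 °C, then Me2S) unmasks the aldehyde, which closes to lactol 5 without any acid treatment.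

Step 3 (the (Z)-β,γ-enal can slip into conjugation or lose its geometry during acetal cleavage). The fallback sets out from 5 and comes back at 9. It reaches the aldehyde by oxidation instead of hydrolysis. Wittig reaction of 5 with the ylide from commercial [3-(tert-butyldimethylsilyloxy)propyl]triphenylphosphonium bromide and NaHMDS (THF, −78 °C → rt) gives (2S,6Z)-9-{[tert-butyl(dimethyl)silyl]oxy}non-6-en-2-ol F2. TBAF in THF gives (3Z,8S)-non-3-ene-1,8-diol F3. TEMPO (10 mol %) with PhI(OAc)2 in CH2Cl2 at rt oxidises only the primary alcohol and delivers 9 under near-neutral conditions.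

Step 7 (the bis-phenoxide ylide may be poorly soluble, and the phenoxides may enolise the sensitive aldehyde and lower yield or Z-selectivity). The fallback sets out from 15 and comes back at 17. It masks the phenols as silyl ethers for the olefination. TBSCl and imidazole in DMF convert 15 into (8-{3,5-bis[(tert-butyldimethylsilyl)oxy]phenyl}octyl)triphenylphosphonium bromide F4. NaHMDS (1.0 equiv, THF, 0 °C) gives the ylide (8-{3,5-bis[(tert-butyldimethylsilyl)oxy]phenyl}octylidene)triphenylphosphorane F5. Its Wittig reaction with 9 at −78 °C gives (2S,6Z,9Z)-17-{3,5-bis[(tert-butyldimethylsilyl)oxy]phenyl}heptadeca-6,9-dien-2-ol F6. TBAF in THF at 0 °C removes both silyl groups to give 17.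

**Further compounds**

F1 | step 1 | (2S)-hept-6-en-2-ol | C[C@H](O)CCCC=C
F2 | step 3 | (2S,6Z)-9-{[tert-butyl(dimethyl)silyl]oxy}non-6-en-2-ol | C[C@H](O)CCC/C=C\CCO[Si](C)(C)C(C)(C)C
F3 | step 3 | (3Z,8S)-non-3-ene-1,8-diol | C[C@H](O)CCC/C=C\CCO
F4 | step 7 | (8-{3,5-bis[(tert-butyldimethylsilyl)oxy]phenyl}octyl)triphenylphosphonium bromide | [Br-].CC(C)(C)[Si](C)(C)Oc1cc(CCCCCCCC[P+](c2ccccc2)(c2ccccc2)c2ccccc2)cc(O[Si](C)(C)C(C)(C)C)c1
F5 | step 7 | (8-{3,5-bis[(tert-butyldimethylsilyl)oxy]phenyl}octylidene)triphenylphosphorane | CC(C)(C)[Si](C)(C)Oc1cc(CCCCCCCC=P(c2ccccc2)(c2ccccc2)c2ccccc2)cc(O[Si](C)(C)C(C)(C)C)c1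
F6 | step 7 | (2S,6Z,9Z)-17-{3,5-bis[(tert-butyldimethylsilyl)oxy]phenyl}heptadeca-6,9-dien-2-ol | C[C@H](O)CCC/C=C\C/C=C\CCCCCCCc1cc(O[Si](C)(C)C(C)(C)C)cc(O[Si](C)(C)C(C)(C)C)c1
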